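Remark on the chemistry: positions are numbered as in guaiane (C1–C15). The C1 configuration of the target is assumed to be the thermodynamically preferred one of the guai-4-en-3-one; the conformational argument is given in step 12.

## Analysis of the target

The target (23) is a guai-4-en-3-one. A cyclopentenone (C1–C5) is fused through C1 and C5 to a cycloheptane (C1, C5, C6, C7, C8, C9, C10), and only C1 is an sp3 fusion atom. There are four stereocentres: C1 (R), C7 (S), C8 (R) and C10 (S). The C8 oxygen, the C7 side chain (C11), the C10 methyl and H1 all lie on one face of the seven-membered ring, so the C1–C2 bond is trans to the C10 methyl. C7 and C8 are contiguous and cis, whereas C10 and C1 are separated from them by the C9 and C6 methylenes; relaying configuration across the ring is therefore as much a problem as closing the ring. The sensitive groups are the methacrylate (a polymerisable Michael acceptor that tolerates neither hydrogenation nor organometallic reagents), the hindered tertiary acetate at C11 (it can eliminate, or migrate to a free C8 hydroxyl across the 1,3-diol) and the γ-hydrogen at C1, which epimerises through the dienolate. The two different esters on a 1,3-diol must be introduced in a fixed order. The strategy rests on the five-membered ring: the C3 carbonyl is flanked by the methyl-bearing C4=C5 alkene and by C2, and C1 is bonded to C10. This is the pattern left by a methyl alkyne (C4≡C5), one carbonyl carbon (C3) and the terminal C1=C2 bond of an allene whose third carbon is C10.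

## Retrosynthetic reasoning

**23 to 22.** The C8–O acyl bond is cut first. The methacrylate would not survive the hydrogenation, the base treatment or the organometallic steps, so it is attached last, to the secondary alcohol 22, in which O11 already carries its acetate.

**22 to 21.** The O8–Si bond is cut. A silyl ether on O8 keeps the two oxygens distinct from the aldol stage onwards and prevents acetyl migration from O11 while C1 and C10 are adjusted.

**21 to 19 to 18.** The C1–H and C10–H bonds are removed. Enone 21 is the C1 epimer of 19, and the two interconvert through dienolate 20, so C1 can be left to equilibrium. Compound 19 is the product of syn addition of two hydrogen atoms to the C1=C10 bond of dienone 18 on the face opposite the C7 and C8 substituents; this sets C10. The cut is made here because the dienone is what the ring-forming step delivers.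

**18 to 17 (key disconnection).** C1–C5, C2–C3 and C3–C4 are cut together. This opens both rings and leaves the acyclic allene-yne 17 plus a carbonyl ligand from the metal. The transform removes all ring strain and ring-size problems in one step and leaves only two stereocentres, C7 and C8, adjacent on an open chain. The forward reaction has to engage the terminal (distal) bond of the allene so that the C6–C9 tether and C10 end up in a seven-membered ring.

**17 to 16 to 15.** The acetyl group on O11 is removed (16), then the C10–CH3 bond. The 1,1-disubstituted allene of 16 is the SN2′ product of a methyl nucleophile and the propargylic methyl ether 15, with methoxide leaving from C2. The ether is chosen as leaving group because it is inert to everything before this point.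

**15 to 13 to 12 to 11.** Both C11–CH3 bonds are cut, which turns the dimethylcarbinol into an acyl group: thioester 13 (via ketone 14), which comes from the silylated imide 12 and the aldol adduct 11. C11 is therefore the former acyl carbon of the auxiliary-bound acid.

**11 to 4 and 9.** The C7–C8 bond is cut. The syn relationship between the C8 hydroxyl and the C6 branch is the signature of an auxiliary-controlled syn aldol between imide 4 (via boron enolate 10) and aldehyde 9. Both stereocentres that must be carried into the key step are made here with reagent control.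

**4 to 1 and 2; 9 to 8 to 5 and 6.** Imide 4 is the N-acyl derivative of auxiliary 2 with acid 1 (via anhydride 3). Aldehyde 9 is the oxidation product of alcohol 8, which is the ring-opening product of oxirane 6 with the acetylide 7 of methyl propargyl ether 5.

## Alternatives that were turned down

**Alternative 1:** An oxy-Cope transform cuts the ring bond C5–C6 and joins C3 to C8, so the hydroazulene is traced back to a bridged tertiary carbinol. In the forward step the potassium alkoxide at C8 (KH, 18-crown-6) rearranges through the 1,5-diene C6=C7–C8–C3–C4=C5; C5–C6 forms as C3–C8 breaks, and the cycloheptanone enolate is silylated to give A1.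
- For it: the charge-accelerated [3,3] shift is fast and strain-driven, the bridged frame forces a cis ring fusion, and the C1/C10 relationship is fixed on a rigid bicycle before the ring exists.
- Against it: A1 carries C3=C4 and an sp3 C5, whereas the target needs C3=O and C4=C5. Oxidation at C3 with alkene transposition must follow, and it erases the C5 centre that the rearrangement controlled. C7 and C8 leave the step as the two carbons of an enol ether, so the cis C7/C8 pair still has to be set by protonation and ketone reduction on a flexible cycloheptane. The bridged substrate, with a quaternary carbinol and four stereocentres, is a synthesis of its own.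
- Comparison: it is stronger on C10/C1, which the chosen route sets only late by hydrogenation and equilibration. The chosen route offers instead C7 and C8 fixed by an auxiliary in open chain, and a ring-forming step that delivers the C3 ketone, the C4 methyl and the C4=C5 alkene exactly as in the target, in clearly fewer steps.

**Alternative 2:** The C7–C8 bond and the C11–O bond are cut, leading back to the cyclopentenone aldehyde A2, which carries a prenyl group on C5 and a 4-oxobutan-2-yl chain on C1. In aqueous H2SO4 the C7=C11 alkene attacks the protonated aldehyde through C7, the seven-membered ring closes, and water traps the tertiary C11 cation to give diol A3.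
- For it: it is the shortest plan. A3 is two acylations from the target, no protecting group is needed, and C1 and C10 are in place before the ring closes.
- Against it: a cationic closure of a seven-membered ring is slow compared with what else A2 can do in acid. The enone can enolise towards C6 and close a six-membered ring onto the aldehyde, the C11 cation can lose a proton instead of taking up water, and the aldehyde can condense with itself. C7 and C8 are formed together with no reagent control, and the target needs them cis while the neighbouring substituents in such closures tend to settle trans.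
- Comparison: it is stronger in step count and protecting-group economy. The chosen route offers a C7/C8 pair of predictable sense from the aldol and a ring closure on a metal template that does not depend on the fate of a carbocation; its stereochemical risk lies at C1/C10, where equilibration is available.

**Alternative 3:** The ring bonds C6–C7 and C9–C10 are cut, giving a siloxy-substituted vinyl diazoester and a cyclopentane bearing an exocyclic diene. With a chiral dirhodium tetracarboxylate such as Rh2(PTAD)4, of the handedness that delivers the drawn C10 configuration, the carbenoid carbon (C7) cyclopropanates the C5=C6 methylene, and the cis-divinylcyclopropane rearranges by a Cope shift to A4.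
- For it: the step is convergent and catalytic-asymmetric, forms two C–C bonds and the ring at once, and sets C10 stereospecifically through the boat-like Cope transition state.
- Against it: A4 has the alkene at C1=C5, a silyl ether at C3, an ester at C7 and an enol ether at C8. C3 must be oxidised, the alkene moved to C4=C5 with creation of C1, the ester turned into the acetoxy-dimethylcarbinol, and the β-keto ester region reduced and protonated to the cis C7/C8 pair, where C7 is epimerisable. The C3 and C4 stereocentres of the diene are made only to be destroyed.
- Comparison: it is stronger in convergence and in setting C10 during ring formation. The chosen route offers the correct oxidation pattern of the five-membered ring directly from the key step and a far shorter sequence after it.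

Key step: step 10

## Route

**Step 1**
Reactants: 1 hex-4-ynoic acid; 2 (S)-4-benzyl-1,3-oxazolidin-2-one
Product: 4 (S)-4-benzyl-3-(hex-4-ynoyl)-1,3-oxazolidin-2-one, via mixed pivalic anhydride 3 (not isolated)
Conditions: PivCl, Et3N, THF, −20 °C; then LiCl, 2, −20 °C → rt
Reagents that add atoms: none
Why: N-acylation of an oxazolidinone through a mixed anhydride (LiCl/Et3N activation of the N–H); attack occurs at the unhindered carbonyl of 3 and the alkyne is inert.

**Step 2**
Reactants: 5 3-methoxyprop-1-yne; 6 oxirane
Product: 8 5-methoxypent-3-yn-1-ol, via lithium acetylide 7 (not isolated)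
Conditions: n-BuLi, THF, −78 °C; BF3·OEt2, then 6, −78 °C
Reagents that add atoms: none
Why: BF3-assisted opening of an epoxide by a lithium acetylide (Yamaguchi alkynylation); oxirane is symmetrical, so there is no regiochemical question, and the propargylic ether is untouched at −78 °C.

**Step 3**
Reactants: 8 5-methoxypent-3-yn-1-ol
Product: 9 5-methoxypent-3-ynal
Conditions: Dess–Martin periodinane, NaHCO3, CH2Cl2, 0 °C → rt; filtered, concentrated cold, used at once
Reagents that add atoms: none
Why: Dess–Martin oxidation is neutral and non-enolising, which is what a β,γ-alkynyl aldehyde needs to avoid the propargyl-to-allenyl shift; 9 is not purified.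

**Step 4**
Reactants: 4 (S)-4-benzyl-3-(hex-4-ynoyl)-1,3-oxazolidin-2-one; 9 5-methoxypent-3-ynal
Product: 11 (S)-4-benzyl-3-[(2S,3R)-2-(but-2-yn-1-yl)-3-hydroxy-7-methoxyhept-5-ynoyl]-1,3-oxazolidin-2-one, via boron Z-enolate 10 (not isolated)
Conditions: Bu2BOTf, i-Pr2NEt, CH2Cl2, 0 °C; 9, −78 → −20 °C; pH 7 buffer, MeOH, 30% H2O2, 0 °C
Reagents that add atoms: none
Why: Evans syn aldol: the Z boron enolate 10 adds to 9 through a chair Zimmerman–Traxler transition state on the enolate face away from the benzyl group, with the two imide carbonyl dipoles opposed. This sets C7 (2S) and C8 (3R) in the syn relationship that becomes the cis 7,8-pair, and at −78 °C the aldehyde meets only the enolate and a hindered ammonium salt.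

**Step 5**
Reactants: 11 (S)-4-benzyl-3-[(2S,3R)-2-(but-2-yn-1-yl)-3-hydroxy-7-methoxyhept-5-ynoyl]-1,3-oxazolidin-2-one
Product: 12 (S)-4-benzyl-3-[(2S,3R)-2-(but-2-yn-1-yl)-3-(tert-butyldimethylsilyloxy)-7-methoxyhept-5-ynoyl]-1,3-oxazolidin-2-one
Conditions: TBSOTf, 2,6-lutidine, CH2Cl2, −78 → 0 °C
Reagents that add atoms: tert-butyldimethylsilyl trifluoromethanesulfonate, CC(C)(C)[Si](C)(C)OS(=O)(=O)C(F)(F)F
Why: Silylation of a secondary alcohol with a silyl triflate and a hindered base; it blocks retro-aldol cleavage and keeps O8 distinct from the later O11.

**Step 6**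
Reactants: 12 (S)-4-benzyl-3-[(2S,3R)-2-(but-2-yn-1-yl)-3-(tert-butyldimethylsilyloxy)-7-methoxyhept-5-ynoyl]-1,3-oxazolidin-2-one
Product: 13 S-ethyl (2S,3R)-2-(but-2-yn-1-yl)-3-(tert-butyldimethylsilyloxy)-7-methoxyhept-5-ynethioate
Conditions: EtSH, n-BuLi, THF, 0 °C
Reagents that add atoms: ethanethiol, CCS
Why: Thiolate cleavage of an N-acyl oxazolidinone: the soft, weakly basic lithium thiolate attacks the exocyclic carbonyl even of hindered α-branched β-silyloxy imides without epimerising C7, and auxiliary 2 is recovered.

**Step 7**
Reactants: 13 S-ethyl (2S,3R)-2-(but-2-yn-1-yl)-3-(tert-butyldimethylsilyloxy)-7-methoxyhept-5-ynethioate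
Product: 15 (3S,4R)-3-(but-2-yn-1-yl)-4-(tert-butyldimethylsilyloxy)-8-methoxy-2-methyloct-6-yn-2-ol, via methyl ketone 14 (not isolated)
Conditions: MeMgBr (4 equiv), Et2O/THF, 0 °C → rt
Reagents that add atoms: methylmagnesium bromide, C[Mg]Br
Why: Double Grignard addition to a thioester: thiolate leaves readily, ketone 14 is more electrophilic than 13 and takes the second methyl, and addition at 0 °C should outrun enolisation so that C7 is kept (anhydrous CeCl3 can be added if enolisation of 14 competes).

**Step 8**
Reactants: 15 (3S,4R)-3-(but-2-yn-1-yl)-4-(tert-butyldimethylsilyloxy)-8-methoxy-2-methyloct-6-yn-2-ol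
Product: 16 (3S,4R)-3-(but-2-yn-1-yl)-4-(tert-butyldimethylsilyloxy)-2,6-dimethylocta-6,7-dien-2-ol
Conditions: MeMgBr (4 equiv), CuBr (10 mol %), Et2O, 0 °C → rt
Reagents that add atoms: methylmagnesium bromide, C[Mg]Br
Why: Copper-catalysed SN2′ substitution of a propargylic ether by a Grignard reagent: the methylcopper species (monovalent copper) delivers methyl to C10, the alkyne carbon remote from the methoxy group, and methoxide leaves from C2 to give the 1,1-disubstituted allene. The magnesium alkoxide of O11 is a spectator, the methyl alkyne has no leaving group and stays, and no stereocentre is formed.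

**Step 9**
Reactants: 16 (3S,4R)-3-(but-2-yn-1-yl)-4-(tert-butyldimethylsilyloxy)-2,6-dimethylocta-6,7-dien-2-ol
Product: 17 (3S,4R)-3-(but-2-yn-1-yl)-4-(tert-butyldimethylsilyloxy)-2,6-dimethylocta-6,7-dien-2-yl acetate
Conditions: Ac2O, Et3N, DMAP, CH2Cl2, 40 °C
Reagents that add atoms: acetic anhydride, CC(=O)OC(C)=O
Why: DMAP-catalysed acylation of a tertiary alcohol through the N-acetylpyridinium ion; O8 is silylated, so only O11 reacts, and the basic medium leaves the allene alone.

**Step 10**
Reactants: 17 (3S,4R)-3-(but-2-yn-1-yl)-4-(tert-butyldimethylsilyloxy)-2,6-dimethylocta-6,7-dien-2-yl acetate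
Product: 18 (7S,8R)-11-acetoxy-8-(tert-butyldimethylsilyloxy)guaia-1(10),4-dien-3-one
Conditions: [Rh(CO)2Cl]2 (5 mol %), CO (1 atm), toluene (0.02 M), 90 °C
Reagents that add atoms: carbon monoxide, [C-]#[O+]
Why: Allenic Pauson–Khand reaction, a carbonylative (2+2+1) cycloaddition whose closest known form is the [Rh(CO)2Cl]2-catalysed cyclocarbonylation of allene-ynes to bicyclo[5.3.0]deca-1,7-dien-9-ones. Monovalent rhodium binds the C4≡C5 alkyne and the terminal C1=C2 bond of the allene and couples them oxidatively to a rhodacyclopentene of trivalent rhodium, forming C1–C5; CO then inserts into a Rh–C bond and reductive elimination forms C2–C3 and C3–C4 and returns monovalent rhodium. The seven-membered ring (C1, C5, C6, C7, C8, C9, C10) closes in the oxidative coupling, with the C6–C9 tether and C10 inside the ring and C1=C10 left exocyclic to the new cyclopentenone; the five-membered ring (C1–C5) closes by CO insertion and reductive elimination. No stereocentre is created, and C7 and C8 sit on the tether and are carried through. The selectivity needed is reaction at the distal rather than the proximal allene bond: square-planar monovalent rhodium prefers the distal bond, and the proximal bond would in addition require a quaternary C10 in a smaller ring. C2 is an unsubstituted CH2, so the metallacycle has no β-hydrogen through which to divert to a cross-conjugated triene, and high dilution holds back intermolecular allene coupling. The adjacent bulky C7 and C8 substituents favour the folded conformer that brings the two π-systems to one metal.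

**Step 11**
Reactants: 18 (7S,8R)-11-acetoxy-8-(tert-butyldimethylsilyloxy)guaia-1(10),4-dien-3-one
Product: 19 (1S,7S,8R,10S)-11-acetoxy-8-(tert-butyldimethylsilyloxy)guai-4-en-3-one
Conditions: H2 (1 atm), 10% Pd/C, EtOAc, rt
Reagents that add atoms: none
Why: Heterogeneous catalytic hydrogenation (syn addition) of the γ,δ-alkene of a dienone: the C1=C10 bond, exocyclic to the cyclopentenone, should be taken before the endocyclic tetrasubstituted C4=C5 bond. The catalyst should approach the face opposite the C8 silyloxy group and the C7 side chain, which gives 10S (methyl cis to O8) and, for the moment, H1 cis to H10 (1S).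

**Step 12**
Reactants: 19 (1S,7S,8R,10S)-11-acetoxy-8-(tert-butyldimethylsilyloxy)guai-4-en-3-one
Product: 21 (1R,7S,8R,10S)-11-acetoxy-8-(tert-butyldimethylsilyloxy)guai-4-en-3-one, via extended dienolate 20 (not isolated)
Conditions: DBU (0.5 equiv), toluene, 60 °C
Reagents that add atoms: none
Why: Base-mediated epimerisation of the γ-carbon through the vinylogous enolate 20; reprotonation at C1 is reversible, and C7, C8 and C10 are not acidic. With C2 trans to the C10 methyl, the ring can place C9 anti to C2 and the methyl gauche only to C2, one gauche interaction fewer than any conformer of the cis epimer, so 21 is expected to predominate.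

**Step 13**
Reactants: 21 (1R,7S,8R,10S)-11-acetoxy-8-(tert-butyldimethylsilyloxy)guai-4-en-3-one
Product: 22 (1R,7S,8R,10S)-11-acetoxy-8-hydroxyguai-4-en-3-one
Conditions: HF·pyridine, pyridine, THF, 0 °C → rt
Reagents that add atoms: none
Why: Fluoride-mediated desilylation under acidic rather than basic conditions; no alkoxide is formed at O8, so acetyl migration from O11 across the 1,3-diol is avoided, and the enone and tertiary acetate are stable.

**Step 14**
Reactants: 22 (1R,7S,8R,10S)-11-acetoxy-8-hydroxyguai-4-en-3-one
Product: 23 (1R,7S,8R,10S)-11-acetoxy-8-(methacryloyloxy)guai-4-en-3-one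
Conditions: methacryloyl chloride, Et3N, DMAP (cat.), CH2Cl2, 0 °C → rt
Reagents that add atoms: methacryloyl chloride, C=C(C)C(Cl)=O
Why: Acylation of a secondary alcohol by an acid chloride with nucleophilic catalysis; acylation should be faster than base-induced acetyl migration, and C1 is already at its equilibrium configuration.

## Compound list

1 | hex-4-ynoic acid | CC#CCCC(=O)O | starting material
2 | (S)-4-benzyl-1,3-oxazolidin-2-one | O=C1N[C@@H](Cc2ccccc2)CO1 | starting material
3 | hex-4-ynoic pivalic anhydride (not isolated) | CC#CCCC(=O)OC(=O)C(C)(C)C | intermediate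
4 | (S)-4-benzyl-3-(hex-4-ynoyl)-1,3-oxazolidin-2-one | CC#CCCC(=O)N1C(=O)OC[C@@H]1Cc1ccccc1 | intermediate
5 | 3-methoxyprop-1-yne | COCC#C | starting material
6 | oxirane | C1CO1 | starting material
7 | (3-methoxyprop-1-yn-1-yl)lithium (not isolated) | [Li]C#CCOC | intermediate
8 | 5-methoxypent-3-yn-1-ol | COCC#CCCO | intermediate
9 | 5-methoxypent-3-ynal | COCC#CCC=O | intermediate
10 | dibutylboron Z-enolate of 4 (not isolated) | CC#CC/C=C(\OB(CCCC)CCCC)N1C(=O)OC[C@@H]1Cc1ccccc1 | intermediate
11 | (S)-4-benzyl-3-[(2S,3R)-2-(but-2-yn-1-yl)-3-hydroxy-7-methoxyhept-5-ynoyl]-1,3-oxazolidin-2-one | O[C@H](CC#CCOC)[C@H](CC#CC)C(=O)N1C(=O)OC[C@@H]1Cc1ccccc1 | intermediate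
12 | (S)-4-benzyl-3-[(2S,3R)-2-(but-2-yn-1-yl)-3-(tert-butyldimethylsilyloxy)-7-methoxyhept-5-ynoyl]-1,3-oxazolidin-2-one | CC(C)(C)[Si](C)(C)O[C@H](CC#CCOC)[C@H](CC#CC)C(=O)N1C(=O)OC[C@@H]1Cc1ccccc1 | intermediate
13 | S-ethyl (2S,3R)-2-(but-2-yn-1-yl)-3-(tert-butyldimethylsilyloxy)-7-methoxyhept-5-ynethioate | CC(C)(C)[Si](C)(C)O[C@H](CC#CCOC)[C@H](CC#CC)C(=O)SCC | intermediate
14 | (3S,4R)-3-(but-2-yn-1-yl)-4-(tert-butyldimethylsilyloxy)-8-methoxyoct-6-yn-2-one (not isolated) | CC(C)(C)[Si](C)(C)O[C@H](CC#CCOC)[C@H](CC#CC)C(C)=O | intermediate
15 | (3S,4R)-3-(but-2-yn-1-yl)-4-(tert-butyldimethylsilyloxy)-8-methoxy-2-methyloct-6-yn-2-ol | CC(C)(C)[Si](C)(C)O[C@H](CC#CCOC)[C@H](CC#CC)C(C)(C)O | intermediate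
16 | (3S,4R)-3-(but-2-yn-1-yl)-4-(tert-butyldimethylsilyloxy)-2,6-dimethylocta-6,7-dien-2-ol | CC(C)(C)[Si](C)(C)O[C@H](CC(C)=C=C)[C@H](CC#CC)C(C)(C)O | intermediate
17 | (3S,4R)-3-(but-2-yn-1-yl)-4-(tert-butyldimethylsilyloxy)-2,6-dimethylocta-6,7-dien-2-yl acetate | CC(C)(C)[Si](C)(C)O[C@H](CC(C)=C=C)[C@H](CC#CC)C(C)(C)OC(C)=O | intermediate
18 | (7S,8R)-11-acetoxy-8-(tert-butyldimethylsilyloxy)guaia-1(10),4-dien-3-one | CC(C)(C)[Si](C)(C)O[C@@H]1CC(C)=C2CC(=O)C(C)=C2C[C@@H]1C(C)(C)OC(C)=O | intermediate
19 | (1S,7S,8R,10S)-11-acetoxy-8-(tert-butyldimethylsilyloxy)guai-4-en-3-one | CC(C)(C)[Si](C)(C)O[C@@H]1C[C@H](C)[C@@H]2CC(=O)C(C)=C2C[C@@H]1C(C)(C)OC(C)=O | intermediate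
20 | extended dienolate (3-oxido-1(5),3-diene) of 19 and 21 (not isolated) | CC(C)(C)[Si](C)(C)O[C@@H]1C[C@H](C)C2=C(C[C@@H]1C(C)(C)OC(C)=O)C(C)=C([O-])C2 | intermediate
21 | (1R,7S,8R,10S)-11-acetoxy-8-(tert-butyldimethylsilyloxy)guai-4-en-3-one | CC(C)(C)[Si](C)(C)O[C@@H]1C[C@H](C)[C@H]2CC(=O)C(C)=C2C[C@@H]1C(C)(C)OC(C)=O | intermediate
22 | (1R,7S,8R,10S)-11-acetoxy-8-hydroxyguai-4-en-3-one | O[C@@H]1C[C@H](C)[C@H]2CC(=O)C(C)=C2C[C@@H]1C(C)(C)OC(C)=O | intermediate
23 | (1R,7S,8R,10S)-11-acetoxy-8-(methacryloyloxy)guai-4-en-3-one | C=C(C)C(=O)O[C@@H]1C[C@H](C)[C@H]2CC(=O)C(C)=C2C[C@@H]1C(C)(C)OC(C)=O | target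

## Step count and least certain steps

Total: 14 steps. Longest linear sequence: 13 steps (steps 2 to 14, from 5 and 6); the branch from 1 and 2 joins at step 4.

**Step 10 (key step).** The most likely failure is intermolecular consumption of the allene (oligomerisation on rhodium) outpacing closure of the seven-membered ring, because the open chain of 17 must fold before both π-systems can bind one metal. Closure through the proximal allene bond is the second possibility. The fallback changes the substrate so that the fold is built in; it sets out from 16 and comes back at 18. Bu4NF in THF removes the silyl group to give (3S,4R)-3-(but-2-yn-1-yl)-2,6-dimethylocta-6,7-diene-2,4-diol F1. 2,2-Dimethoxypropane with pyridinium tosylate ties O8 and O11 into the acetonide (5S,6R)-5-(but-2-yn-1-yl)-2,2,4,4-tetramethyl-6-(2-methylbuta-2,3-dien-1-yl)-1,3-dioxane F2, in which the two arms are cis on a six-membered ring and therefore held gauche. The same rhodium-catalysed cyclocarbonylation then gives (7S,8R)-8,11-(isopropylidenedioxy)guaia-1(10),4-dien-3-one F3. Aqueous acetic acid frees (7S,8R)-8,11-dihydroxyguaia-1(10),4-dien-3-one F4. TBSOTf (one equivalent) with 2,6-lutidine at −78 °C silylates the secondary hydroxyl to give (7S,8R)-8-(tert-butyldimethylsilyloxy)-11-hydroxyguaia-1(10),4-dien-3-one F5, and acetylation as in step 9 returns 18.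

**Step 4 (with step 3).** The most likely failure is isomerisation of 9 to the conjugated allenyl aldehyde, or its self-condensation, before the enolate has consumed it, because the CH2 between the formyl group and the alkyne is both α-carbonyl and propargylic. The fallback masks the alkyne; it sets out from 8 and comes back at 11. Co2(CO)8 in CH2Cl2 gives the hexacarbonyldicobalt complex of 5-methoxypent-3-yn-1-ol F6. Dess–Martin oxidation gives the hexacarbonyldicobalt complex of 5-methoxypent-3-ynal F7, in which the alkyne carbons are bound to the cluster and cannot shift to an allene. Aldol addition of enolate 10 (from 4, with Bu2BOTf in slight deficit so that no free Lewis acid ionises the complexed propargylic ether) gives the cobalt-complexed aldol adduct F8, and (NH4)2Ce(NO3)6 in acetone at 0 °C removes the metal to return 11.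

**Step 11.** The most likely failure is poor facial discrimination at C10, with hydrogen delivered partly syn to O8, or sluggish uptake at the tetrasubstituted alkene so that forcing conditions begin to reduce C4=C5. The fallback replaces surface hydrogenation by an electron-transfer 1,6-reduction; it sets out from 18 and comes back at 21. SmI2 (divalent samarium) in THF/HMPA with t-BuOH at −78 °C reduces the dienone; C10 is then protonated as a carbanion, which should place the methyl pseudo-equatorial and cis to O8 under product-stability rather than approach control. The resulting dienolate 20 is protonated, and the DBU treatment of step 12 finishes the equilibration at C1 to give 21. No new isolable compound arises.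

**Step 12.** The most likely failure is an equilibrium at C1 that stops at a mixture, since the preference for 21 rests on a single gauche interaction and may depend on the bulky C8 silyl ether; separating and resubmitting 19 is the routine remedy. The fallback moves the equilibration to the end, where the stable epimer is the target itself; it sets out from 19 and comes back at 23. HF·pyridine gives (1S,7S,8R,10S)-11-acetoxy-8-hydroxyguai-4-en-3-one F9, methacryloylation as in step 14 gives (1S,7S,8R,10S)-11-acetoxy-8-(methacryloyloxy)guai-4-en-3-one F10, and DBU in toluene equilibrates C1 to give 23.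

## Further compounds

F1 | step 10 | (3S,4R)-3-(but-2-yn-1-yl)-2,6-dimethylocta-6,7-diene-2,4-diol | O[C@H](CC(C)=C=C)[C@H](CC#CC)C(C)(C)O
F2 | step 10 | (5S,6R)-5-(but-2-yn-1-yl)-2,2,4,4-tetramethyl-6-(2-methylbuta-2,3-dien-1-yl)-1,3-dioxane | CC1(C)O[C@H](CC(C)=C=C)[C@H](CC#CC)C(C)(C)O1
F3 | step 10 | (7S,8R)-8,11-(isopropylidenedioxy)guaia-1(10),4-dien-3-one | CC1(C)O[C@@H]2CC(C)=C3CC(=O)C(C)=C3C[C@@H]2C(C)(C)O1
F4 | step 10 | (7S,8R)-8,11-dihydroxyguaia-1(10),4-dien-3-one | O[C@@H]1CC(C)=C2CC(=O)C(C)=C2C[C@@H]1C(C)(C)O
F5 | step 10 | (7S,8R)-8-(tert-butyldimethylsilyloxy)-11-hydroxyguaia-1(10),4-dien-3-one | CC(C)(C)[Si](C)(C)O[C@@H]1CC(C)=C2CC(=O)C(C)=C2C[C@@H]1C(C)(C)O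
F6 | step 4 | hexacarbonyldicobalt complex of 5-methoxypent-3-yn-1-ol | COCC12C3(CCO)[Co]1(=C=O)(=C=O)(=C=O)[Co]23(=C=O)(=C=O)=C=O
F7 | step 4 | hexacarbonyldicobalt complex of 5-methoxypent-3-ynal | COCC12C3(CC=O)[Co]1(=C=O)(=C=O)(=C=O)[Co]23(=C=O)(=C=O)=C=O
F8 | step 4 | hexacarbonyldicobalt complex (at the C5–C6 alkyne of the heptynoyl chain) of aldol adduct 11 | O[C@H](CC12C3(COC)[Co]1(=C=O)(=C=O)(=C=O)[Co]23(=C=O)(=C=O)=C=O)[C@H](CC#CC)C(=O)N1C(=O)OC[C@@H]1Cc1ccccc1
F0 | step 11 | none | none
F9 | step 12 | (1S,7S,8R,10S)-11-acetoxy-8-hydroxyguai-4-en-3-one | O[C@@H]1C[C@H](C)[C@@H]2CC(=O)C(C)=C2C[C@@H]1C(C)(C)OC(C)=O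
F10 | step 12 | (1S,7S,8R,10S)-11-acetoxy-8-(methacryloyloxy)guai-4-en-3-one | C=C(C)C(=O)O[C@@H]1C[C@H](C)[C@@H]2CC(=O)C(C)=C2C[C@@H]1C(C)(C)OC(C)=O
A1 | alternative 1 | cis-fused hydroazulene with C8 trimethylsilyl enol ether, C11 methoxymethyl ether on C7 and C3=C4 alkene | C[Si](C)(C)OC1=C(C(C)(C)OCOC)C[C@@H]2C(C)=CC[C@@H]2[C@@H](C)C1
A2 | alternative 2 | (3S)-3-[(1R)-3-methyl-2-(3-methylbut-2-en-1-yl)-4-oxocyclopent-2-en-1-yl]butanal | O=CC[C@H](C)[C@H]1CC(=O)C(C)=C1CC=C(C)C
A3 | alternative 2 | (1R,7S,8R,10S)-8,11-dihydroxyguai-4-en-3-one | O[C@@H]1C[C@H](C)[C@H]2CC(=O)C(C)=C2C[C@@H]1C(C)(C)O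
A4 | alternative 3 | hydroazulene with C1=C5 alkene, C7 methyl ester, C8 tert-butyldimethylsilyl enol ether, C3 silyl ether and C10 methyl | COC(=O)C1=C(O[Si](C)(C)C(C)(C)C)C[C@H](C)C2=C(C1)[C@H](C)[C@H](O[Si](C)(C)C(C)(C)C)C2
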